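Numbering: ring A (cyclohexene) C1=C10, C2, C3, C4, C5; ring B (cyclopentane) C5–C9; lactone on C7/C8. The route rests on disconnecting the C4–C5 bond at the spiro carbon. Ring A is grown from a cyclopentanol: a β-hydroxy selenide, in which the carbinol carbon C10 of a ring carrying the C2/C3 oxygens and the C4 methyl is bonded to selenium-bearing C5 of a cis-fused ring-B bicycle, loses selenium under silver activation. C4 then shifts from C10 to C5, which in one operation enlarges the five-membered ring to ring A, creates the C10 ketone and sets the spiro stereocentre. The step exploits the C10–C5–C4 array: an oxidised carbon and a stereocentre flanking the quaternary spiro atom.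

Key step: step 9

Remarks on the chemistry:
- Full numbering: ring A is C1(H)=C10–C5–C4(CH3 = C15)–C3(OH)–C2(OH); C10 carries C14H2–O–angelate; ring B is C5–C6–C7–C8–C9; the lactone is C7–C11(=C13H2)–C12(=O)–O–C8.
- Assumption: 1, 7, 8, 18 and 24 are purchased; 1 and 7 belong to the two enantiomeric series of 4-oxygenated cyclopent-2-enone.
- Compound 13 is drawn with the configurations expected at C5 and C10; the C10 configuration is lost in step 9.

Step 1
Reactants: 1 (S)-4-(tert-butyldimethylsilyloxy)cyclopent-2-en-1-one
Product: 2 (S)-4-(tert-butyldimethylsilyloxy)-2-iodocyclopent-2-en-1-one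
Conditions: I2, pyridine, CH2Cl2, 0 °C to rt
Reagents that add atoms: iodine, II
Why: α-Iodination of the enone by the addition–iodination–elimination sequence, with pyridine as nucleophilic catalyst and base, should place iodine on the α-carbon only and leave the silyloxy stereocentre untouched.

Step 2
Reactants: 2 (S)-4-(tert-butyldimethylsilyloxy)-2-iodocyclopent-2-en-1-one
Product: 3 (S)-4-(tert-butyldimethylsilyloxy)-2-methylcyclopent-2-en-1-one
Conditions: MeZnCl (THF solution), Pd(PPh3)4 (5 mol %), THF, 0 °C to rt
Reagents that add atoms: methylzinc chloride, C[Zn]Cl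
Why: Negishi cross-coupling of the α-iodoenone under neutral conditions should install the methyl group (C15) without β-elimination of the silyloxy group.

Step 3
Reactants: 3 (S)-4-(tert-butyldimethylsilyloxy)-2-methylcyclopent-2-en-1-one
Product: 5 (2S,3S,4S)-4-(tert-butyldimethylsilyloxy)-3-hydroxy-2-methylcyclopentan-1-one, via pinacol boronate 4 (not isolated)
Conditions: B2pin2, CuCl (5 mol %), NaOtBu (10 mol %), DPEphos (5 mol %), MeOH (2 equiv), THF, rt; then NaBO3·4H2O, THF/H2O, rt
Reagents that add atoms: bis(pinacolato)diboron, CC1(C)OB(OC1(C)C)B1OC(C)(C)C(C)(C)O1 (boryl group of 4); sodium perborate, [Na+].[O-]OB=O (oxygen of 5)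
Why: Copper-catalysed conjugate borylation should deliver boron to the β-carbon anti to the neighbouring silyloxy group, protonation and equilibration place the α-methyl trans to boron, and perborate oxidation of the C–B bond proceeds with retention, so the all-trans ketone (C2, C3 and C4 of the target) should result.

Step 4
Reactants: 5 (2S,3S,4S)-4-(tert-butyldimethylsilyloxy)-3-hydroxy-2-methylcyclopentan-1-one
Product: 6 (2S,3S,4S)-3,4-bis(tert-butyldimethylsilyloxy)-2-methylcyclopentan-1-one
Conditions: TBSOTf (1.1 equiv), 2,6-lutidine, CH2Cl2, −78 °C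
Reagents that add atoms: tert-butyldimethylsilyl triflate, CC(C)(C)[Si](C)(C)OS(=O)(=O)C(F)(F)F
Why: O-Silylation of the secondary alcohol at low temperature with a hindered base should outrun enol silylation and β-elimination of the β-hydroxy ketone.

Step 5
Reactants: 7 (R)-4-hydroxycyclopent-2-en-1-one; 8 2-bromoethyl trifluoromethanesulfonate
Product: 9 (R)-4-(2-bromoethoxy)cyclopent-2-en-1-one
Conditions: 2,6-di-tert-butyl-4-methylpyridine, CH2Cl2, rt to 40 °C
Reagents that add atoms: none
Why: O-Alkylation of the alcohol by a primary alkyl triflate, buffered by a hindered non-nucleophilic pyridine, avoids the acid- or base-induced dehydration of the 4-hydroxy enone and leaves C8 untouched.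

Step 6
Reactants: 9 (R)-4-(2-bromoethoxy)cyclopent-2-en-1-one
Product: 10 (3aS,6aR)-hexahydro-2H-cyclopenta[b]furan-5(3H)-one (cis-fused 2-oxabicyclo[3.3.0]octan-7-one)
Conditions: Bu3SnH (slow addition), AIBN (cat.), benzene (0.02 M), 80 °C
Reagents that add atoms: none
Why: 5-exo-trig radical cyclisation (Ueno–Stork type, with an ether tether) of the β-alkoxyethyl radical onto the enone β-carbon forms C7–C11; the two-atom tether can only reach the face of C8–O, which sets C7 cis to C8.

Step 7
Reactants: 10 (3aS,6aR)-hexahydro-2H-cyclopenta[b]furan-5(3H)-one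
Product: 11 (3aS,6aR)-5,5-bis(methylselanyl)hexahydro-2H-cyclopenta[b]furan
Conditions: MeSeH, ZnCl2, CH2Cl2, 0 °C to rt
Reagents that add atoms: methaneselenol, C[SeH]
Why: Lewis-acid-promoted selenoketalisation of the ketone; the cyclic ether and both stereocentres are inert to these conditions.

Step 8
Reactants: 11 (3aS,6aR)-5,5-bis(methylselanyl)hexahydro-2H-cyclopenta[b]furan; 6 (2S,3S,4S)-3,4-bis(tert-butyldimethylsilyloxy)-2-methylcyclopentan-1-one
Product: 13 β-hydroxy selenide, (2S,3S,4S)-3,4-bis(tert-butyldimethylsilyloxy)-2-methyl-1-[(3aS,6aR)-5-(methylselanyl)hexahydro-2H-cyclopenta[b]furan-5-yl]cyclopentan-1-ol (SeMe on the concave face of the bicycle, C5–C10 bond trans to the ring methyl), via α-selanyl alkyllithium 12 (not isolated)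
Conditions: n-BuLi (1.05 equiv), THF, −78 °C; then 6, −78 °C; H2O
Reagents that add atoms: n-butyllithium, CCCC[Li] (lithium of 12)
Why: Selenium–lithium exchange gives a tertiary α-selanyl carbanion, a weakly basic but strongly nucleophilic reagent for 1,2-addition to hindered enolisable ketones; the C5–C10 bond should form on the convex face of the cis-bicycle (selenium ends concave) and anti to the C4 methyl.

Step 9
Reactants: 13 β-hydroxy selenide
Product: 14 spiro ketone: ring A as cyclohexanone (C10=O, C1H2, C2–OTBS, C3–OTBS, C4–CH3), spiro at C5 to ring B, which is cis-fused at C7/C8 to a tetrahydrofuran (C8–O–C12H2–C11H2–C7)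
Conditions: AgBF4 (1.5 equiv), basic Al2O3, CH2Cl2, 0 °C to rt
Reagents that add atoms: none
Why: Monovalent silver binds the soft selenium of 13 and makes MeSe a leaving group on tertiary C5; as the C5–Se bond ionises, the antiperiplanar C10–C4 bond of the cyclopentanol migrates to C5 and the carbinol oxygen collapses to the C10 ketone, a semipinacol 1,2-shift whose closest precedent is the one-carbon ring homologation of β-hydroxyalkyl selenides (a Tiffeneau–Demjanov-type ring expansion). Ring A is thus closed not by cyclisation but by enlargement of the five-membered carbinol ring (C10, C1, C2, C3, C4) to the six-membered ring, through formation of C4–C5 and cleavage of C4–C10. The only new stereocentre, spiro C5, is set with inversion: selenium lies on the concave face of the bicycle, so C4 enters on the convex face and C10 is pushed to the concave face, which is also the sterically preferred outcome if a free tertiary cation intervenes; C4 migrates with retention and C2, C3, C7 and C8 are not involved. The step needs migration of C4 rather than C1 and rearrangement rather than oxirane closure or proton loss: C4 is the more substituted carbon, which migrates preferentially in this cationic shift, and the base-free conditions with alumina as acid scavenger disfavour oxirane formation and protect the silyl ethers.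

Step 10
Reactants: 14 spiro ketone
Product: 15 keto lactone (as 14, with C12 oxidised to the lactone carbonyl)
Conditions: RuCl3·xH2O (5 mol %), NaIO4 (4 equiv), CCl4/MeCN/H2O, rt
Reagents that add atoms: sodium periodate, [Na+].[O-]I(=O)(=O)=O
Why: RuO4 generated in situ oxidises the ether α-methylene C12 to the lactone carbonyl (ether-to-lactone C–H oxidation); the methine C8–H and the silyl-ether C–H bonds are slower for steric and electronic reasons, and no stereocentre is touched.

Step 11
Reactants: 15 keto lactone
Product: 17 enol triflate (C10(OTf)=C1), via potassium enolate 16 (not isolated)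
Conditions: KHMDS (1.1 equiv), THF, −78 °C; then PhNTf2, −78 to 0 °C
Reagents that add atoms: potassium hexamethyldisilazide, C[Si](C)(C)N([K])[Si](C)(C)C (potassium of 16); N-phenyl-bis(trifluoromethanesulfonimide), FC(F)(F)S(=O)(=O)N(c1ccccc1)S(=O)(=O)C(F)(F)F
Why: Kinetic enolisation can occur only towards C1 (C5 is quaternary and the lactone α-protons are less acidic), and O-triflation of the enolate at low temperature should outrun β-elimination of the C2 silyloxy group.

Step 12
Reactants: 17 enol triflate; 18 (tributylstannyl)methanol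
Product: 19 allylic alcohol (C10–C14H2OH, C10=C1)
Conditions: Pd(PPh3)4 (10 mol %), LiCl (3 equiv), 1,4-dioxane, 100 °C
Reagents that add atoms: none
Why: Stille coupling (oxidative addition of zerovalent palladium to the enol triflate, chloride-assisted transfer of the hydroxymethyl group from tin, reductive elimination) forms C10–C14 and gives the allylic alcohol directly.

Step 13
Reactants: 19 allylic alcohol
Product: 23 α-methylene lactone (C11=C13H2) with free C14–OH, via dilithium alkoxide enolate 20 (not isolated), via Mannich base 21 (not isolated), via trimethylammonium iodide 22 (not isolated)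
Conditions: LDA (2.3 equiv), THF, −78 °C; CH2=NMe2+ I−, −78 °C to rt; then MeI, MeOH, rt; then aq. NaHCO3, CH2Cl2
Reagents that add atoms: lithium diisopropylamide, CC(C)N([Li])C(C)C (lithium of 20); N,N-dimethylmethyleneiminium iodide, C=[N+](C)C.[I-]; iodomethane, CI (N-methyl of 22)
Why: Mannich aminomethylation of the lactone enolate at C11 (the C14 alkoxide is only reversibly engaged), followed by quaternisation and E1cB loss of trimethylamine, gives the exocyclic methylene; C7 and C8 cannot epimerise under these conditions.

Step 14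
Reactants: 23 α-methylene lactone alcohol; 24 angelic acid, (Z)-2-methylbut-2-enoic acid
Product: 26 bis-TBS ether of the target (C14 angelate), via mixed anhydride 25 (not isolated)
Conditions: 24, 2,4,6-trichlorobenzoyl chloride, Et3N, toluene, rt; then 23, toluene, 75 °C (no DMAP)
Reagents that add atoms: 2,4,6-trichlorobenzoyl chloride, O=C(Cl)c1c(Cl)cc(Cl)cc1Cl (aroyl group of 25)
Why: Yamaguchi esterification through the mixed anhydride without nucleophilic catalyst should transfer the (Z)-acyl group without isomerisation to the (E)-isomer, and C14–OH is the only free hydroxyl.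

Step 15
Reactants: 26 bis-TBS ether of the target
Product: 27 target, the 2,3-diol 14-angelate α-methylene lactone (CNP0224912.1)
Conditions: HF·pyridine, pyridine/THF, 0 °C to rt
Reagents that add atoms: none
Why: Fluoride-mediated cleavage of both secondary silyl ethers under buffered conditions should be tolerated by the α-methylene lactone, the angelate and the allylic diol.

Compound list
1 | (S)-4-(tert-butyldimethylsilyloxy)cyclopent-2-en-1-one | O=C1C[C@H](O[Si](C)(C)C(C)(C)C)C=C1 | starting material
2 | (S)-4-(tert-butyldimethylsilyloxy)-2-iodocyclopent-2-en-1-one | O=C1C[C@H](O[Si](C)(C)C(C)(C)C)C=C1I | intermediate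
3 | (S)-4-(tert-butyldimethylsilyloxy)-2-methylcyclopent-2-en-1-one | O=C1C[C@H](O[Si](C)(C)C(C)(C)C)C=C1C | intermediate
4 | (2S,3S,4S)-4-(tert-butyldimethylsilyloxy)-2-methyl-3-(4,4,5,5-tetramethyl-1,3,2-dioxaborolan-2-yl)cyclopentan-1-one (not isolated) | O=C1C[C@H](O[Si](C)(C)C(C)(C)C)[C@@H](B2OC(C)(C)C(C)(C)O2)[C@@H]1C | intermediate
5 | (2S,3S,4S)-4-(tert-butyldimethylsilyloxy)-3-hydroxy-2-methylcyclopentan-1-one | O=C1C[C@H](O[Si](C)(C)C(C)(C)C)[C@@H](O)[C@@H]1C | intermediate
6 | (2S,3S,4S)-3,4-bis(tert-butyldimethylsilyloxy)-2-methylcyclopentan-1-one | O=C1C[C@H](O[Si](C)(C)C(C)(C)C)[C@@H](O[Si](C)(C)C(C)(C)C)[C@@H]1C | intermediate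
7 | (R)-4-hydroxycyclopent-2-en-1-one | O=C1C=C[C@H](O)C1 | starting material
8 | 2-bromoethyl trifluoromethanesulfonate | BrCCOS(=O)(=O)C(F)(F)F | starting material
9 | (R)-4-(2-bromoethoxy)cyclopent-2-en-1-one | O=C1C=C[C@H](OCCBr)C1 | intermediate
10 | (3aS,6aR)-hexahydro-2H-cyclopenta[b]furan-5(3H)-one | C1C[C@H]2CC(=O)C[C@H]2O1 | intermediate
11 | (3aS,6aR)-5,5-bis(methylselanyl)hexahydro-2H-cyclopenta[b]furan | C1C[C@H]2CC([Se]C)([Se]C)C[C@H]2O1 | intermediate
12 | (3aS,6aR)-5-lithio-5-(methylselanyl)hexahydro-2H-cyclopenta[b]furan (not isolated) | C1C[C@H]2CC([Li])([Se]C)C[C@H]2O1 | intermediate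
13 | β-hydroxy selenide: C5 bears SeMe (concave face) and the C10 carbinol carbon of the 2-methyl-3,4-bis(TBSO)cyclopentanol | C1C[C@H]2C[C@]([Se]C)([C@@]3(O)C[C@H](O[Si](C)(C)C(C)(C)C)[C@@H](O[Si](C)(C)C(C)(C)C)[C@@H]3C)C[C@H]2O1 | intermediate
14 | spiro ketone: C10 ketone, C2/C3 bis-TBS ether, C4 methyl, tetrahydrofuran on C7/C8 | C1C[C@H]2C[C@]3(C[C@H]2O1)C(=O)C[C@H](O[Si](C)(C)C(C)(C)C)[C@@H](O[Si](C)(C)C(C)(C)C)[C@@H]3C | intermediate
15 | keto lactone: as 14 with the C12 lactone carbonyl | O=C1C[C@H]2C[C@]3(C[C@H]2O1)C(=O)C[C@H](O[Si](C)(C)C(C)(C)C)[C@@H](O[Si](C)(C)C(C)(C)C)[C@@H]3C | intermediate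
16 | potassium enolate of 15 (C10–OK, C10=C1) (not isolated) | O=C1C[C@H]2C[C@]3(C[C@H]2O1)C(O[K])=C[C@H](O[Si](C)(C)C(C)(C)C)[C@@H](O[Si](C)(C)C(C)(C)C)[C@@H]3C | intermediate
17 | enol triflate (C10–OTf, C10=C1) | O=C1C[C@H]2C[C@]3(C[C@H]2O1)C(OS(=O)(=O)C(F)(F)F)=C[C@H](O[Si](C)(C)C(C)(C)C)[C@@H](O[Si](C)(C)C(C)(C)C)[C@@H]3C | intermediate
18 | (tributylstannyl)methanol | CCCC[Sn](CCCC)(CCCC)CO | starting material
19 | allylic alcohol (C14–OH on C10, C10=C1) | O=C1C[C@H]2C[C@]3(C[C@H]2O1)C(CO)=C[C@H](O[Si](C)(C)C(C)(C)C)[C@@H](O[Si](C)(C)C(C)(C)C)[C@@H]3C | intermediate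
20 | dilithium species: C14 alkoxide and lactone enolate (not isolated) | [Li]OC1=C[C@H]2C[C@]3(C[C@H]2O1)C(CO[Li])=C[C@H](O[Si](C)(C)C(C)(C)C)[C@@H](O[Si](C)(C)C(C)(C)C)[C@@H]3C | intermediate
21 | Mannich base: C11–CH2NMe2 lactone, C11 epimers (not isolated) | CN(C)CC1C(=O)O[C@@H]2C[C@@]3(C[C@H]12)C(CO)=C[C@H](O[Si](C)(C)C(C)(C)C)[C@@H](O[Si](C)(C)C(C)(C)C)[C@@H]3C | intermediate
22 | trimethylammonium iodide of 21 (not isolated) | C[N+](C)(C)CC1C(=O)O[C@@H]2C[C@@]3(C[C@H]12)C(CO)=C[C@H](O[Si](C)(C)C(C)(C)C)[C@@H](O[Si](C)(C)C(C)(C)C)[C@@H]3C.[I-] | intermediate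
23 | α-methylene lactone with free C14–OH and C2/C3 bis-TBS ether | C=C1C(=O)O[C@@H]2C[C@@]3(C[C@H]12)C(CO)=C[C@H](O[Si](C)(C)C(C)(C)C)[C@@H](O[Si](C)(C)C(C)(C)C)[C@@H]3C | intermediate
24 | angelic acid, (Z)-2-methylbut-2-enoic acid | C/C=C(/C)C(=O)O | starting material
25 | angelic 2,4,6-trichlorobenzoic mixed anhydride (not isolated) | C/C=C(/C)C(=O)OC(=O)c1c(Cl)cc(Cl)cc1Cl | intermediate
26 | bis-TBS ether of the target | C=C1C(=O)O[C@@H]2C[C@@]3(C[C@H]12)C(COC(=O)/C(C)=C\C)=C[C@H](O[Si](C)(C)C(C)(C)C)[C@@H](O[Si](C)(C)C(C)(C)C)[C@@H]3C | intermediate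
27 | target: C14 angelate, C2/C3 trans-diol, C11(13)-methylene 8,12-olide on the spiro[4.5]decene core | C=C1C(=O)O[C@@H]2C[C@@]3(C[C@H]12)C(COC(=O)/C(C)=C\C)=C[C@H](O)[C@@H](O)[C@@H]3C | target

Total step count: 15. Longest linear sequence: 12 steps (steps 1–4, then 8–15).

Steps most likely to fail

Step 9 (key step). What may go wrong: after ionisation at C5 the C10 hydroxyl may close onto C5 (oxirane) or a proton may be lost instead of the 1,2-shift; the methylene carbon C1 may compete with C4 as migrating group; and if the carbanion in step 8 was captured on the concave face, the stereospecific shift would deliver the C5 epimer. Fallback, setting out from 13 and returning at 14: oxidation of the selenide with H2O2/pyridine should give the selenoxide F1, whose syn-elimination at 20–40 °C should give the tertiary allylic alcohol F2 (double bond inside ring B; the C5=C6 isomer is drawn, the C5=C9 isomer is equivalent). F2 would then undergo a hydrogen-atom-transfer-initiated radical–polar crossover semipinacol rearrangement (cobalt salen catalyst C36H52CoN2O2 with divalent cobalt, N-fluoro-2,4,6-trimethylpyridinium triflate, PhSiH3, acetone, 0 °C). Hydrogen adds to the ring-B CH, the tertiary C5 radical is oxidised to the cation, and C4 migrates on the convex face. This erases the C5 configuration of 13, so the facial preference of the bicycle alone decides, and the sequence should converge on 14.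

Step 8. What may go wrong: proton transfer from the enolisable ketone 6 to the carbanion with β-elimination of a silyloxy group, slow bond formation between two fully substituted carbons, or bond formation on the concave face. Fallback, setting out from 10 (with 6) and returning at 14: condensation of 10 with hydrazine should give the hydrazone F3, and iodination (I2, tetramethylguanidine, THF) the alkenyl iodide F4 (double-bond regioisomers are equivalent for what follows). Iodine–lithium exchange with t-BuLi at −78 °C gives the alkenyllithium F5, which CeCl3 converts into the alkenylcerium dichloride F6. This small, weakly basic sp2 nucleophile should add to 6 to give the allylic alcohol F2 directly. F2 is carried to 14 by the radical–polar crossover rearrangement described under step 9, so compounds 11–13 are by-passed.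

Step 5. What may go wrong: alkylation by the deactivated primary triflate may be slow enough for the sensitive 4-hydroxy enone to dehydrate and dimerise. Fallback, setting out from 7 and returning at 10: haloacetalisation of 7 with ethyl vinyl ether and NBS (CH2Cl2, −20 °C) should give the bromoacetal F7. Ueno–Stork radical cyclisation (Bu3SnH, AIBN, benzene, 80 °C) should give the cis-fused keto acetal F8. Ionic reduction (Et3SiH, BF3·OEt2, CH2Cl2, −78 °C) then removes the ethoxy group via the oxocarbenium ion to give 10, by-passing 9.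

Further compounds
F1 | step 9 | selenoxide of 13 | C1C[C@H]2C[C@]([Se](C)=O)([C@@]3(O)C[C@H](O[Si](C)(C)C(C)(C)C)[C@@H](O[Si](C)(C)C(C)(C)C)[C@@H]3C)C[C@H]2O1
F2 | step 9 | tertiary allylic alcohol (ring-B alkene C5=C6, C10 carbinol) | C1C[C@H]2C=C(C[C@H]2O1)[C@@]1(O)C[C@H](O[Si](C)(C)C(C)(C)C)[C@@H](O[Si](C)(C)C(C)(C)C)[C@@H]1C
F3 | step 8 | hydrazone of 10 | C1C[C@H]2CC(=NN)C[C@H]2O1
F4 | step 8 | alkenyl iodide from 10 | C1C[C@H]2C=C(I)C[C@H]2O1
F5 | step 8 | alkenyllithium from F4 | C1C[C@H]2C=C([Li])C[C@H]2O1
F6 | step 8 | alkenylcerium dichloride from F5 | C1C[C@H]2C=C([Ce](Cl)Cl)C[C@H]2O1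
F7 | step 5 | (4R)-4-(2-bromo-1-ethoxyethoxy)cyclopent-2-en-1-one (acetal epimers) | O=C1C=C[C@H](OC(CBr)OCC)C1
F8 | step 5 | (3aS,6aR)-2-ethoxyhexahydro-2H-cyclopenta[b]furan-5(3H)-one (acetal epimers) | CCOC1C[C@H]2CC(=O)C[C@H]2O1
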